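Everything rests on cutting the dihydrobenzofuran at O1–C7a and C3a–C3. In ring B (its benzene ring) O1 sits on C7a, meta to the C4 methoxy group, and C3 on C3a, ortho to it: exactly the pattern formed when an aryne with OMe beside the triple bond takes a nucleophile at its far carbon and an electrophile at its near carbon. One operation therefore joins an epoxy alkoxide to the aryne, forming both bonds, closing the five-membered ring and setting C3 trans to C2. The aryne precursor is an ortho-silyl triflate of ring B already bearing the benzyl-protected 2-aryl-3-(hydroxymethyl)oxolane; its partner is a vanillin-derived anti epoxy alcohol.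

Key step: step 12

Remark: ring A is the oxolane-bound 3-oxy-4-methoxyphenyl group, ring B the benzene ring of the dihydrobenzofuran and ring C the 4-oxy-3-methoxyphenyl group on its C2; aldehydes 1 and 18 are bought O-benzylated, and every selectivity named below is an expectation.

Step 1
Reactants: 1 O-benzylisovanillin; 2 vinylmagnesium bromide
Product: 3 racemic ring A vinyl carbinol
Conditions: THF, 0 °C
Reagents that add atoms: none
Why: Grignard addition of the vinyl nucleophile to the non-enolisable aldehyde should give the allylic alcohol as a racemate, which is resolved in the next step.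

Step 2
Reactants: 3 racemic ring A vinyl carbinol
Product: 4 ring A anti epoxy alcohol
Conditions: Ti(OiPr)4 (10 mol%), L-(+)-DIPT (12 mol%), TBHP (0.45 equiv), 4 Å MS, CH2Cl2, −20 °C
Reagents that add atoms: tert-butyl hydroperoxide, CC(C)(C)OO
Why: Sharpless kinetic resolution, in which the Ti(OiPr)4/L-(+)-DIPT catalyst should epoxidise the (R)-enantiomer of 3 much faster than its antipode and on the tartrate-controlled face, so that with less than half an equivalent of oxidant the anti epoxy alcohol with the (S)-carbinol centre forms while (S)-3 stays behind; only the carbinol centre is carried forward.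

Step 3
Reactants: 4 ring A anti epoxy alcohol
Product: 5 ring A epoxy propargyl ether
Conditions: propargyl bromide, NaH, Bu4NI (cat.), THF, 0 °C
Reagents that add atoms: propargyl bromide, C#CCBr
Why: Williamson etherification in which the sodium alkoxide is generated in the presence of the reactive propargylic bromide in THF, so that O-alkylation should outrun Payne migration and leave both stereocentres untouched.

Step 4
Reactants: 5 ring A epoxy propargyl ether
Product: 6 methylidene oxolane alcohol
Conditions: Cp2TiCl2, Zn, THF, rt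
Reagents that add atoms: none
Why: Reductive epoxide opening by Cp2TiCl (trivalent titanium) places the radical on the internal carbon, and its 5-exo-dig cyclisation onto the alkyne should set C3 trans to the C2 aryl group because the bulky CH2OTi substituent avoids that group in the envelope-like transition state; the vinyl radical is then reduced and protonated to the exocyclic alkene.

Step 5
Reactants: 6 methylidene oxolane alcohol
Product: 7 methylidene oxolane benzyl ether
Conditions: BnBr, NaH, Bu4NI (cat.), THF/DMF, 0 °C → rt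
Reagents that add atoms: benzyl bromide, BrCc1ccccc1
Why: Williamson benzylation caps the only free hydroxyl group so that no O–H bond is present in the later organolithium and aryne steps.

Step 6
Reactants: 7 methylidene oxolane benzyl ether; 8 3-bromo-5-methoxyphenol
Product: 10 oxolane phenol, via alkyl-9-BBN adduct 9 (not isolated)
Conditions: 9-BBN, THF, rt → 50 °C; then 8, Pd(dppf)Cl2 (5 mol%), 3 M aq. K3PO4, DMF, 60 °C
Reagents that add atoms: none
Why: Hydroboration followed by B-alkyl Suzuki–Miyaura coupling, in which 9-BBN should add to the exocyclic alkene from the face opposite the adjacent C3 CH2OBn group, so that the new C4–H lies trans and the CH2–B arm cis to it (3,4-cis), and the alkylborane then couples with the bromide, whose phenol is tolerated as the phenoxide under excess base.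

Step 7
Reactants: 10 oxolane phenol
Product: 11 oxolane aryl carbamate
Conditions: i-PrNCO, Et3N (cat.), CH2Cl2, rt
Reagents that add atoms: isopropyl isocyanate, CC(C)N=C=O
Why: Amine-catalysed addition of the phenol to the isocyanate (carbamoylation) installs a strong ortho-directing group that can later be removed without acid, which the electron-rich 2-aryloxolane would not tolerate.

Step 8
Reactants: 11 oxolane aryl carbamate
Product: 15 ortho-silyl carbamate, via N-silyl carbamate 12 (not isolated), via aryllithium 13 (not isolated), via N-silyl C-silyl carbamate 14 (not isolated)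
Conditions: TMSOTf, TMEDA, Et2O, 0 °C → rt; n-BuLi, TMEDA, −78 °C; TMSCl, −78 °C → rt; then H2O/MeOH
Reagents that add atoms: chlorotrimethylsilane, C[Si](C)(C)Cl
Why: Directed ortho-metalation, in which the carbamate N–H is first masked as the N-silyl derivative and n-BuLi/TMEDA at −78 °C then removes the ring B proton flanked by the carbamate and methoxy oxygens much faster than any benzylic proton, the aryllithium being silylated by TMSCl and the N–Si bond hydrolysed on work-up.

Step 9
Reactants: 15 ortho-silyl carbamate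
Product: 17 silyl triflate (aryne precursor), via silyl phenol 16 (not isolated)
Conditions: DBU, Et2NH, MeCN, 40 °C; then PhNTf2, rt
Reagents that add atoms: N-phenylbis(trifluoromethanesulfonimide), O=S(=O)(N(c1ccccc1)S(=O)(=O)C(F)(F)F)C(F)(F)F
Why: Base-induced E1cB cleavage of the carbamate (the released isocyanate is scavenged by Et2NH) frees the ortho-silyl phenoxide, whose O-sulfonylation by PhNTf2 in the same pot gives the ortho-silylaryl triflate with the silyl group between OMe and OTf, the arrangement that leads to the aryne across C3a–C7a.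

Step 10
Reactants: 18 O-benzylvanillin; 2 vinylmagnesium bromide
Product: 19 racemic ring C vinyl carbinol
Conditions: THF, 0 °C
Reagents that add atoms: none
Why: Grignard addition as in step 1 should give the racemic allylic alcohol.

Step 11
Reactants: 19 racemic ring C vinyl carbinol
Product: 20 ring C anti epoxy alcohol
Conditions: Ti(OiPr)4 (10 mol%), D-(−)-DIPT (12 mol%), TBHP (0.45 equiv), 4 Å MS, CH2Cl2, −20 °C
Reagents that add atoms: tert-butyl hydroperoxide, CC(C)(C)OO
Why: Sharpless kinetic resolution with the enantiomeric tartrate should epoxidise (S)-19 fast and anti-selectively, setting the (R)-carbinol and (S)-oxirane centres, while (R)-19 stays behind.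

Step 12
Reactants: 20 ring C anti epoxy alcohol; 17 silyl triflate (aryne precursor)
Product: 23 tris-benzyl ether of the target, via potassium alkoxide 21 (not isolated), via aryne 22 (not isolated)
Conditions: 20 (1.5 equiv), KH, 18-crown-6, THF, −20 °C; then 17, CsF, −20 °C → rt
Reagents that add atoms: none
Why: Proposed new method: CsF removes the SiMe3 group of 17 and triflate departs, giving the 3-methoxyaryne 22; alkoxide 21 adds to C7a, the aryne carbon remote from OMe, and the aryl anion thus placed on C3a attacks the internal carbon of the tethered epoxide from the rear. The closest known reactions are additions of oxygen nucleophiles to 3-alkoxyarynes at the carbon meta to the alkoxy group, aryne insertion cascades in which the aryl anion is captured intramolecularly, and Parham-type 5-exo epoxide openings by aryllithiums. The dihydrofuran ring closes in the 5-exo-tet mode, which keeps nucleophile, carbon and leaving oxygen collinear, whereas 6-endo attack at the terminal CH2 would give a chroman. C2 keeps the carbinol configuration of 20 because only its O–H bond reacts, and the new centre C3 is set by inversion at the (S)-oxirane carbon, so that the anti epoxy alcohol should give the 2,3-trans ring. The step needs regioselective addition at C7a, secured by the OMe-induced distortion of the aryne and the inductive stabilisation of an anion ortho to OMe, and ring closure faster than protonation, secured by making the alkoxide with KH (H2 is the only by-product) so that no N–H or O–H donor is present. Payne migration of 21 is limited by forming it cold and adding 17 and CsF at once.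

Step 13
Reactants: 23 tris-benzyl ether of the target
Product: 24 target CNP0242386.1
Conditions: H2 (1 atm), 10% Pd/C, EtOAc, rt
Reagents that add atoms: none
Why: Catalytic hydrogenolysis over Pd/C at 1 atm in a neutral solvent should cleave the two aryl benzyl ethers and the alkyl benzyl ether while leaving the benzylic C–O bonds of the oxolane and dihydrofuran rings, which are not activated without acid, and no stereocentre is involved.

Compound list
1 | 3-(benzyloxy)-4-methoxybenzaldehyde (O-benzylisovanillin) | O=Cc1ccc(OC)c(OCc2ccccc2)c1 | starting material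
2 | vinylmagnesium bromide | C=C[Mg]Br | starting material
3 | rac-1-[3-(benzyloxy)-4-methoxyphenyl]prop-2-en-1-ol | OC(C=C)c1ccc(OC)c(OCc2ccccc2)c1 | intermediate
4 | (S)-[3-(benzyloxy)-4-methoxyphenyl][(R)-oxiran-2-yl]methanol (anti) | O[C@@H](c1ccc(OC)c(OCc2ccccc2)c1)[C@H]1CO1 | intermediate
5 | (R)-2-{(S)-[3-(benzyloxy)-4-methoxyphenyl](prop-2-yn-1-yloxy)methyl}oxirane | C#CCO[C@@H](c1ccc(OC)c(OCc2ccccc2)c1)[C@H]1CO1 | intermediate
6 | [(2R,3S)-2-[3-(benzyloxy)-4-methoxyphenyl]-4-methylideneoxolan-3-yl]methanol (2,3-trans) | C=C1CO[C@@H](c2ccc(OC)c(OCc3ccccc3)c2)[C@@H]1CO | intermediate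
7 | (2R,3S)-2-[3-(benzyloxy)-4-methoxyphenyl]-3-[(benzyloxy)methyl]-4-methylideneoxolane | C=C1CO[C@@H](c2ccc(OC)c(OCc3ccccc3)c2)[C@@H]1COCc1ccccc1 | intermediate
8 | 3-bromo-5-methoxyphenol | COc1cc(O)cc(Br)c1 | starting material
9 | 9-{[(3S,4S,5R)-5-[3-(benzyloxy)-4-methoxyphenyl]-4-[(benzyloxy)methyl]oxolan-3-yl]methyl}-9-borabicyclo[3.3.1]nonane | COc1ccc([C@@H]2OC[C@@H](CB3C4CCCC3CCC4)[C@H]2COCc2ccccc2)cc1OCc1ccccc1 | intermediate
10 | 3-{[(3S,4S,5R)-5-[3-(benzyloxy)-4-methoxyphenyl]-4-[(benzyloxy)methyl]oxolan-3-yl]methyl}-5-methoxyphenol (2,3-trans-3,4-cis oxolane) | COc1ccc([C@@H]2OC[C@@H](Cc3cc(O)cc(OC)c3)[C@H]2COCc2ccccc2)cc1OCc1ccccc1 | intermediate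
11 | N-(propan-2-yl)carbamate of phenol 10 | COc1ccc([C@@H]2OC[C@@H](Cc3cc(OC(=O)NC(C)C)cc(OC)c3)[C@H]2COCc2ccccc2)cc1OCc1ccccc1 | intermediate
12 | N-(trimethylsilyl) derivative of carbamate 11 | COc1ccc([C@@H]2OC[C@@H](Cc3cc(OC(=O)N(C(C)C)[Si](C)(C)C)cc(OC)c3)[C@H]2COCc2ccccc2)cc1OCc1ccccc1 | intermediate
13 | aryllithium from 12, lithium on the ring B carbon between the OMe and carbamate oxygens | COc1ccc([C@@H]2OC[C@@H](Cc3cc(OC(=O)N(C(C)C)[Si](C)(C)C)c([Li])c(OC)c3)[C@H]2COCc2ccccc2)cc1OCc1ccccc1 | intermediate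
14 | N-(trimethylsilyl) derivative of 15 | COc1ccc([C@@H]2OC[C@@H](Cc3cc(OC(=O)N(C(C)C)[Si](C)(C)C)c([Si](C)(C)C)c(OC)c3)[C@H]2COCc2ccccc2)cc1OCc1ccccc1 | intermediate
15 | 5-{[(3S,4S,5R)-5-[3-(benzyloxy)-4-methoxyphenyl]-4-[(benzyloxy)methyl]oxolan-3-yl]methyl}-3-methoxy-2-(trimethylsilyl)phenyl N-(propan-2-yl)carbamate | COc1ccc([C@@H]2OC[C@@H](Cc3cc(OC(=O)NC(C)C)c([Si](C)(C)C)c(OC)c3)[C@H]2COCc2ccccc2)cc1OCc1ccccc1 | intermediate
16 | 5-{[(3S,4S,5R)-5-[3-(benzyloxy)-4-methoxyphenyl]-4-[(benzyloxy)methyl]oxolan-3-yl]methyl}-3-methoxy-2-(trimethylsilyl)phenol | COc1ccc([C@@H]2OC[C@@H](Cc3cc(O)c([Si](C)(C)C)c(OC)c3)[C@H]2COCc2ccccc2)cc1OCc1ccccc1 | intermediate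
17 | 5-{[(3S,4S,5R)-5-[3-(benzyloxy)-4-methoxyphenyl]-4-[(benzyloxy)methyl]oxolan-3-yl]methyl}-3-methoxy-2-(trimethylsilyl)phenyl trifluoromethanesulfonate | COc1ccc([C@@H]2OC[C@@H](Cc3cc(OC)c([Si](C)(C)C)c(OS(=O)(=O)C(F)(F)F)c3)[C@H]2COCc2ccccc2)cc1OCc1ccccc1 | intermediate
18 | 4-(benzyloxy)-3-methoxybenzaldehyde (O-benzylvanillin) | O=Cc1ccc(OCc2ccccc2)c(OC)c1 | starting material
19 | rac-1-[4-(benzyloxy)-3-methoxyphenyl]prop-2-en-1-ol | OC(C=C)c1ccc(OCc2ccccc2)c(OC)c1 | intermediate
20 | (R)-[4-(benzyloxy)-3-methoxyphenyl][(S)-oxiran-2-yl]methanol (anti) | O[C@H](c1ccc(OCc2ccccc2)c(OC)c1)[C@@H]1CO1 | intermediate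
21 | potassium alkoxide of 20 | [K+].[O-][C@H](c1ccc(OCc2ccccc2)c(OC)c1)[C@@H]1CO1 | intermediate
22 | aryne from 17: ring B with a C3a≡C7a triple bond next to the OMe-bearing carbon, oxolane unit unchanged | COc1ccc([C@@H]2OC[C@@H](CC3=CC#CC(OC)=C3)[C@H]2COCc2ccccc2)cc1OCc1ccccc1 | intermediate
23 | [(2S,3R)-2-[4-(benzyloxy)-3-methoxyphenyl]-6-{[(3S,4S,5R)-5-[3-(benzyloxy)-4-methoxyphenyl]-4-[(benzyloxy)methyl]oxolan-3-yl]methyl}-4-methoxy-2,3-dihydro-1-benzofuran-3-yl]methanol | COc1ccc([C@@H]2OC[C@@H](Cc3cc(OC)c4c(c3)O[C@H](c3ccc(OCc5ccccc5)c(OC)c3)[C@H]4CO)[C@H]2COCc2ccccc2)cc1OCc1ccccc1 | intermediate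
24 | [(2S,3R)-2-(4-hydroxy-3-methoxyphenyl)-6-{[(3S,4S,5R)-5-(3-hydroxy-4-methoxyphenyl)-4-(hydroxymethyl)oxolan-3-yl]methyl}-4-methoxy-2,3-dihydro-1-benzofuran-3-yl]methanol (CNP0242386.1) | COc1ccc([C@@H]2OC[C@@H](Cc3cc(OC)c4c(c3)O[C@H](c3ccc(O)c(OC)c3)[C@H]4CO)[C@H]2CO)cc1O | target

Total step count: 13. Longest linear sequence: 11 steps (steps 1–9, 12 and 13).

Steps most likely to fail

Step 12 (new method). The aryl anion on C3a may be protonated before it reaches the epoxide, the alkoxide may undergo Payne migration before it meets the aryne, or ring closure may drift to the 6-endo mode. The fallback uses known chemistry, sets out from 15 and 18 and returns at 23. Ipso-iododesilylation of 15 (ICl, CH2Cl2, −78 °C) gives the iodo carbamate F1, and cleavage with DBU/Et2NH gives the 2-iodophenol F2. In parallel, Horner–Wadsworth–Emmons olefination of 18 (triethyl phosphonoacetate, NaH) gives the ethyl cinnamate F3, reduction with i-Bu2AlH gives the cinnamyl alcohol F4, and Sharpless epoxidation (Ti(OiPr)4, L-(+)-DIPT, TBHP) gives the (2S,3S)-epoxy alcohol F5. The phenoxide of F2 opens F5 at the benzylic carbon with inversion (NaOH, aq. dioxane, 70 °C) to give the aryl ether diol F6. Selective primary sulfonylation (TsCl, Bu2SnO cat., Et3N) gives the tosylate F7, and K2CO3/MeOH closes it to the aryl ether epoxide F8, which has the configuration of O-arylated 20. Iodine–lithium exchange (t-BuLi, THF, −78 → 0 °C) then triggers a Parham-type 5-exo epoxide opening by the aryllithium, with inversion, to give 23.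

Step 6. Hydroboration may proceed with poor facial selectivity, because the C2 aryl group lies on the face that has to be attacked, and oxidative addition to the phenoxide-bearing bromide may be slow. The fallback sets C4 in a radical ring closure instead; it sets out from 4 and 8 and returns at 10. Silylation of 8 (i-Pr3SiCl, imidazole) gives the silyl ether F9, Heck reaction with ethyl acrylate (Pd(OAc)2, P(o-tol)3, Et3N) gives the cinnamate F10, i-Bu2AlH gives the allylic alcohol F11, and Appel bromination (CBr4, PPh3) gives the cinnamyl bromide F12. Williamson etherification of 4 with F12 (NaH, THF, 0 °C) gives the epoxy cinnamyl ether F13. Cp2TiCl (from Cp2TiCl2 and Zn) opens the epoxide and the radical closes 5-exo-trig onto the styrene through a chair-like transition state that should set C3 trans to C2 and C4 cis to C3, giving the oxolane alcohol F14. Neutral benzylation (2-benzyloxy-1-methylpyridinium triflate, MgO, PhCF3, 85 °C) gives the benzyl ether F15, and Bu4NF removes the silyl group to give 10.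

Step 8. n-BuLi may remove benzylic protons (benzyl ethers, oxolane C2–H) in competition with the ring B proton, or incomplete N-silylation may let the carbamate fragment. The fallback brings ring B in with silyl and triflate groups already in place; it sets out from 7 and returns at 17. Commercial 3-methoxy-2-(trimethylsilyl)phenyl triflate (COc1cccc(OS(=O)(=O)C(F)(F)F)c1[Si](C)(C)C) is C–H borylated at the position meta to both oxygen substituents ([Ir(OMe)(cod)]2, dtbpy, B2pin2) to give the aryl boronate F16, and CuBr2 (MeOH/H2O) converts it into the aryl bromide F17. Alkene 7 is hydroborated as in step 6 and the alkylborane 9 is coupled with F17 (Pd(dppf)Cl2, K3PO4, THF/DMF, rt), the unhindered C–Br bond reacting in preference to the silyl-flanked triflate, to give 17 directly.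

Further compounds
F1 | step 12 | iodo carbamate: 15 with iodine in place of SiMe3 | COc1ccc([C@@H]2OC[C@@H](Cc3cc(OC(=O)NC(C)C)c(I)c(OC)c3)[C@H]2COCc2ccccc2)cc1OCc1ccccc1
F2 | step 12 | 2-iodophenol: 16 with iodine in place of SiMe3 | COc1ccc([C@@H]2OC[C@@H](Cc3cc(O)c(I)c(OC)c3)[C@H]2COCc2ccccc2)cc1OCc1ccccc1
F3 | step 12 | ethyl (E)-3-[4-(benzyloxy)-3-methoxyphenyl]prop-2-enoate | CCOC(=O)/C=C/c1ccc(OCc2ccccc2)c(OC)c1
F4 | step 12 | (E)-3-[4-(benzyloxy)-3-methoxyphenyl]prop-2-en-1-ol | OC/C=C/c1ccc(OCc2ccccc2)c(OC)c1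
F5 | step 12 | [(2S,3S)-3-[4-(benzyloxy)-3-methoxyphenyl]oxiran-2-yl]methanol | OC[C@@H]1O[C@H]1c1ccc(OCc2ccccc2)c(OC)c1
F6 | step 12 | (2S,3R)-3-[4-(benzyloxy)-3-methoxyphenyl]-3-(aryloxy)propane-1,2-diol, aryl being the iodinated ring B of F2 | COc1ccc([C@@H]2OC[C@@H](Cc3cc(O[C@H](c4ccc(OCc5ccccc5)c(OC)c4)[C@@H](O)CO)c(I)c(OC)c3)[C@H]2COCc2ccccc2)cc1OCc1ccccc1
F7 | step 12 | primary 4-methylbenzenesulfonate of diol F6 | COc1ccc([C@@H]2OC[C@@H](Cc3cc(O[C@H](c4ccc(OCc5ccccc5)c(OC)c4)[C@@H](O)COS(=O)(=O)c4ccc(C)cc4)c(I)c(OC)c3)[C@H]2COCc2ccccc2)cc1OCc1ccccc1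
F8 | step 12 | aryl ether epoxide: 20 O-arylated by the iodinated ring B of F2, (R) at the ether carbon and (S) at the oxirane | COc1ccc([C@@H]2OC[C@@H](Cc3cc(O[C@H](c4ccc(OCc5ccccc5)c(OC)c4)[C@@H]4CO4)c(I)c(OC)c3)[C@H]2COCc2ccccc2)cc1OCc1ccccc1
F9 | step 6 | (3-bromo-5-methoxyphenoxy)tri(propan-2-yl)silane | COc1cc(Br)cc(O[Si](C(C)C)(C(C)C)C(C)C)c1
F10 | step 6 | ethyl (E)-3-{3-methoxy-5-[tri(propan-2-yl)silyloxy]phenyl}prop-2-enoate | CCOC(=O)/C=C/c1cc(OC)cc(O[Si](C(C)C)(C(C)C)C(C)C)c1
F11 | step 6 | (E)-3-{3-methoxy-5-[tri(propan-2-yl)silyloxy]phenyl}prop-2-en-1-ol | OC/C=C/c1cc(OC)cc(O[Si](C(C)C)(C(C)C)C(C)C)c1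
F12 | step 6 | (E)-1-(3-bromoprop-1-en-1-yl)-3-methoxy-5-[tri(propan-2-yl)silyloxy]benzene | BrC/C=C/c1cc(OC)cc(O[Si](C(C)C)(C(C)C)C(C)C)c1
F13 | step 6 | epoxy cinnamyl ether: 4 O-alkylated by F12 | O([C@@H](c1ccc(OC)c(OCc2ccccc2)c1)[C@H]1CO1)C/C=C/c1cc(OC)cc(O[Si](C(C)C)(C(C)C)C(C)C)c1
F14 | step 6 | [(2R,3S,4S)-2-[3-(benzyloxy)-4-methoxyphenyl]-4-{3-methoxy-5-[tri(propan-2-yl)silyloxy]benzyl}oxolan-3-yl]methanol | COc1ccc([C@@H]2OC[C@@H](Cc3cc(OC)cc(O[Si](C(C)C)(C(C)C)C(C)C)c3)[C@H]2CO)cc1OCc1ccccc1
F15 | step 6 | benzyl ether of F14 (tri(propan-2-yl)silyl ether of 10) | COc1ccc([C@@H]2OC[C@@H](Cc3cc(OC)cc(O[Si](C(C)C)(C(C)C)C(C)C)c3)[C@H]2COCc2ccccc2)cc1OCc1ccccc1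
F16 | step 8 | 3-methoxy-5-(4,4,5,5-tetramethyl-1,3,2-dioxaborolan-2-yl)-2-(trimethylsilyl)phenyl trifluoromethanesulfonate | COc1cc(B2OC(C)(C)C(C)(C)O2)cc(OS(=O)(=O)C(F)(F)F)c1[Si](C)(C)C
F17 | step 8 | 5-bromo-3-methoxy-2-(trimethylsilyl)phenyl trifluoromethanesulfonate | COc1cc(Br)cc(OS(=O)(=O)C(F)(F)F)c1[Si](C)(C)C
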